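**Retrosynthetic overview**

1. Feature used: ring B holds C5 and the adjacent C8/C9 centres, while C10 is sp2 (C1=C10) in the target. A trienone with its ketone at C1 inside the tether can therefore build both rings and treat C10 as a throw-away centre.
2. Key disconnection: C5–C10 and C8–C9 by intramolecular Diels–Alder reaction of trienone 26 (diene C5=C6–C7=C8, enone C9=C10–C1=O). Rings A and B form together in step 16.
3. 26 ⇒ aldehyde 16 + vinyl iodide 23 (C1–C10 bond by Nozaki–Hiyama–Kishi coupling, then oxidation); 23 comes from (R)-citronellol (C13) by alkyne carboalumination.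
4. 16 ⇒ glutamic-acid-derived lactone 1. Its stereocentre becomes C2 and steers the α,α-dialkylation that sets quaternary C4; the lactone keeps the C2–O/C4–carboxyl pair masked until the C2 oxygen is silylated.
5. After the cycloaddition: hydrogenation of C6=C7, enol triflate formation and reduction to C1=C10, then Mitsunobu inversion at C2 with acetic acid.

Key step: step 16

Remark (numbering): ring A = C1–C5 and C10; ring B = C5–C10. C4 carries the methyl ester and a methyl; C8 carries C17; C9 carries C20 and the chain C11–C15 (methyl C16 on C13). β is the face of ring A that carries the C4 ester and H5.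

Assumption: minor isomers that converge later (the C3 epimer of 4, both carbinol epimers of 25) are carried on, and any (E,Z)-diene in 10 is removed by chromatography.

**Route**

Step 1
Reactants: 1 (S)-5-(hydroxymethyl)dihydrofuran-2(3H)-one
Product: 2 (S)-5-(trityloxymethyl)dihydrofuran-2(3H)-one
Conditions: TrCl, pyridine, DMAP (cat.), CH2Cl2, rt
Reagents that add atoms: trityl chloride, ClC(c1ccccc1)(c1ccccc1)c1ccccc1
Why: Tritylation of the primary alcohol gives the bulky ether that later shields one lactone face; the stereocentre (future C2) comes from the chiral pool and is not touched.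

Step 2
Reactants: 2 (S)-5-(trityloxymethyl)dihydrofuran-2(3H)-one
Product: 4 (3R,5S)-3-methyl-5-(trityloxymethyl)dihydrofuran-2(3H)-one, via lithium enolate 3 (not isolated)
Conditions: LiN(i-Pr)2, THF, −78 °C; MeI, −78 → −40 °C
Reagents that add atoms: iodomethane, CI
Why: Enolate alkylation installs the C4 methyl, mainly trans to the trityloxymethyl group; the new centre is made planar again in step 3, so its configuration does not matter.

Step 3
Reactants: 4 (3R,5S)-3-methyl-5-(trityloxymethyl)dihydrofuran-2(3H)-one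
Product: 6 (3S,5S)-3-(hydroxymethyl)-3-methyl-5-(trityloxymethyl)dihydrofuran-2(3H)-one, via lithium enolate 5 (not isolated)
Conditions: LiN(i-Pr)2, THF, −78 °C; CH2O (gas, from cracked paraformaldehyde), −78 °C; AcOH quench
Reagents that add atoms: formaldehyde, C=O
Why: Aldol-type hydroxymethylation of the tetrasubstituted enolate should occur anti to the trityloxymethyl group, as in the known diastereoselective α,α-dialkylation of this lactone, which sets quaternary C4 (S) with CH2OH trans to CH2OTr.

Step 4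
Reactants: 6 (3S,5S)-3-(hydroxymethyl)-3-methyl-5-(trityloxymethyl)dihydrofuran-2(3H)-one
Product: 7 (3S,5S)-3-methyl-2-oxo-5-(trityloxymethyl)tetrahydrofuran-3-carbaldehyde
Conditions: Dess–Martin periodinane, CH2Cl2, rt; used crude
Reagents that add atoms: none
Why: Dess–Martin oxidation of the neopentyl alcohol gives the C5 aldehyde, which cannot epimerise because its α-carbon is quaternary.

Step 5
Reactants: 7 (3S,5S)-3-methyl-2-oxo-5-(trityloxymethyl)tetrahydrofuran-3-carbaldehyde; 8 diethyl (E)-but-2-enylphosphonate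
Product: 10 (3S,5S)-3-methyl-3-[(1E,3E)-penta-1,3-dienyl]-5-(trityloxymethyl)dihydrofuran-2(3H)-one, via lithiated phosphonate 9 (not isolated)
Conditions: 8, n-BuLi, THF, −78 °C; then 7, −78 °C → rt
Reagents that add atoms: none
Why: Horner–Wadsworth–Emmons olefination through the α-carbon of the allylic phosphonate anion should form the new C5=C6 bond (E) and keep the (E)-C7=C8 bond; the aldehyde is non-enolisable and far more electrophilic than the lactone.

Step 6
Reactants: 10 (3S,5S)-3-methyl-3-[(1E,3E)-penta-1,3-dienyl]-5-(trityloxymethyl)dihydrofuran-2(3H)-one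
Product: 13 (2S,3E,5E)-2-[(2S)-2-(tert-butyldimethylsilyloxy)-3-(trityloxy)propyl]-2-methylhepta-3,5-dienoic acid, via potassium hydroxy carboxylate 11 (not isolated), via bis-silylated acid 12 (not isolated)
Conditions: KOH, MeOH/THF/H2O, rt, evaporate to dryness; TBSCl, imidazole, DMF, rt; K2CO3 (cat.), MeOH/H2O, rt, pH 5 work-up
Reagents that add atoms: potassium hydroxide, [K+].[OH-]; tert-butyldimethylsilyl chloride, CC(C)(C)[Si](C)(C)Cl
Why: Saponification, silylation of both oxygens and selective hydrolysis of the labile silyl ester open the lactone with the C2 oxygen capped, so the γ-hydroxy acid is never free to re-lactonise; no stereocentre is touched.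

Step 7
Reactants: 13 (2S,3E,5E)-2-[(2S)-2-(tert-butyldimethylsilyloxy)-3-(trityloxy)propyl]-2-methylhepta-3,5-dienoic acid
Product: 14 methyl (2S,3E,5E)-2-[(2S)-2-(tert-butyldimethylsilyloxy)-3-(trityloxy)propyl]-2-methylhepta-3,5-dienoate
Conditions: MeI, K2CO3, DMF, rt
Reagents that add atoms: iodomethane, CI
Why: O-alkylation of the carboxylate (SN2 on iodomethane) is insensitive to the hindrance at the quaternary α-carbon and gives the methyl ester of the target.

Step 8
Reactants: 14 methyl (2S,3E,5E)-2-[(2S)-2-(tert-butyldimethylsilyloxy)-3-(trityloxy)propyl]-2-methylhepta-3,5-dienoate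
Product: 15 methyl (2S,3E,5E)-2-[(2S)-2-(tert-butyldimethylsilyloxy)-3-hydroxypropyl]-2-methylhepta-3,5-dienoate
Conditions: camphorsulfonic acid (cat.), MeOH/CH2Cl2, 0 °C, short reaction time
Reagents that add atoms: none
Why: Acid-catalysed methanolysis removes the trityl ether through the trityl cation, which methanol traps; the secondary silyl ether should survive at 0 °C, and the short time limits δ-lactonisation.

Step 9
Reactants: 15 methyl (2S,3E,5E)-2-[(2S)-2-(tert-butyldimethylsilyloxy)-3-hydroxypropyl]-2-methylhepta-3,5-dienoate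
Product: 16 methyl (2S,3E,5E)-2-[(2S)-2-(tert-butyldimethylsilyloxy)-3-oxopropyl]-2-methylhepta-3,5-dienoate
Conditions: Dess–Martin periodinane, CH2Cl2, 0 °C → rt; used at once
Reagents that add atoms: none
Why: Dess–Martin oxidation gives the α-silyloxy aldehyde (C1) under non-basic conditions, so C2 should not epimerise.

Step 10
Reactants: 17 (R)-citronellol
Product: 18 tert-butyl{[(3R)-3,7-dimethyloct-6-enyl]oxy}dimethylsilane
Conditions: TBSCl, imidazole, DMF, rt
Reagents that add atoms: tert-butyldimethylsilyl chloride, CC(C)(C)[Si](C)(C)Cl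
Why: Standard silylation protects the C15 hydroxyl; the C13 stereocentre comes from citronellol.

Step 11
Reactants: 18 tert-butyl{[(3R)-3,7-dimethyloct-6-enyl]oxy}dimethylsilane
Product: 20 (4R)-6-(tert-butyldimethylsilyloxy)-4-methylhexanal, via ozonide 19 (not isolated)
Conditions: O3, CH2Cl2, −78 °C; PPh3, −78 °C → rt
Reagents that add atoms: ozone, [O-][O+]=O
Why: Ozonolysis with reductive work-up cleaves the trisubstituted alkene to the aldehyde whose carbon becomes C9; the remote stereocentre is unaffected.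

Step 12
Reactants: 20 (4R)-6-(tert-butyldimethylsilyloxy)-4-methylhexanal
Product: 21 tert-butyldimethyl{[(3R)-3-methylhept-6-ynyl]oxy}silane
Conditions: dimethyl (1-diazo-2-oxopropyl)phosphonate, K2CO3, MeOH, 0 °C → rt
Reagents that add atoms: dimethyl (1-diazo-2-oxopropyl)phosphonate, COP(=O)(OC)C(=[N+]=[N-])C(C)=O
Why: Ohira–Bestmann (Seyferth–Gilbert) homologation converts the aldehyde into the terminal alkyne under mild base and adds the carbon that becomes C10.

Step 13
Reactants: 21 tert-butyldimethyl{[(3R)-3-methylhept-6-ynyl]oxy}silane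
Product: 23 tert-butyl{[(3R,6E)-7-iodo-3,6-dimethylhept-6-enyl]oxy}dimethylsilane, via alkenylalane 22 (not isolated)
Conditions: Me3Al, Cp2ZrCl2 (cat.), CH2Cl2, 0 °C → rt; I2, THF, −30 → 0 °C
Reagents that add atoms: trimethylaluminium, C[Al](C)C; iodine, II
Why: Negishi zirconium-catalysed carboalumination adds methyl (C20) and aluminium syn across the alkyne with aluminium at the terminus, and iodinolysis with retention gives the (E)-vinyl iodide.

Step 14
Reactants: 16 methyl (2S,3E,5E)-2-[(2S)-2-(tert-butyldimethylsilyloxy)-3-oxopropyl]-2-methylhepta-3,5-dienoate; 23 tert-butyl{[(3R,6E)-7-iodo-3,6-dimethylhept-6-enyl]oxy}dimethylsilane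
Product: 25 methyl (2S,3E,5E)-2-[(2S,4E,8R)-2,10-bis(tert-butyldimethylsilyloxy)-3-hydroxy-5,8-dimethyldec-4-enyl]-2-methylhepta-3,5-dienoate (both carbinol epimers), via alkenylchromium dichloride 24 (not isolated)
Conditions: CrCl2 (excess), NiCl2 (cat.), DMSO/THF, rt
Reagents that add atoms: none
Why: Nozaki–Hiyama–Kishi coupling forms the C1–C10 bond with retention of the alkene geometry and adds chemoselectively to the aldehyde beside the methyl ester; the new carbinol centre is removed in step 15.

Step 15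
Reactants: 25 methyl (2S,3E,5E)-2-[(2S,4E,8R)-2,10-bis(tert-butyldimethylsilyloxy)-3-hydroxy-5,8-dimethyldec-4-enyl]-2-methylhepta-3,5-dienoate
Product: 26 methyl (2S,3E,5E)-2-[(2S,4E,8R)-2,10-bis(tert-butyldimethylsilyloxy)-5,8-dimethyl-3-oxodec-4-enyl]-2-methylhepta-3,5-dienoate
Conditions: Dess–Martin periodinane, CH2Cl2, 0 °C → rt
Reagents that add atoms: none
Why: Dess–Martin oxidation of both allylic alcohol epimers converges on the (E)-enone without base, so C2 and the enone geometry should be kept.

Step 16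
Reactants: 26 methyl (2S,3E,5E)-2-[(2S,4E,8R)-2,10-bis(tert-butyldimethylsilyloxy)-5,8-dimethyl-3-oxodec-4-enyl]-2-methylhepta-3,5-dienoate
Product: 27 cis-fused 2α,15-bis(tert-butyldimethylsilyloxy)-1-oxo-6-ene adduct (H5/H8/H10 β; C17/C20 α; C11 chain β; C4 ester β)
Conditions: Me2AlCl (2 equiv), CH2Cl2, −78 → −20 °C; aq. NaHCO3
Reagents that add atoms: none
Why: Me2AlCl binds the C1 carbonyl and lowers the enone LUMO, and the (E,E)-diene adds to the (E)-enone in a concerted but asynchronous [4+2] cycloaddition of the kind established for Lewis-acid-promoted type 1 intramolecular Diels–Alder reactions of 1,7,9-decatrien-3-ones. Ring B (C5–C10) closes by the cycloaddition itself through the new C5–C10 and C8–C9 bonds, and ring A (C1–C5, C10) closes in the same event as a fused six-membered carbocycle because the four-atom tether C1–C4 already links C10 to C5. C5 and C8 follow from suprafacial addition to the (E,E)-diene (H5 and H8 cis), and C9 and C10 from suprafacial addition to the (E)-enone with the tether carbonyl under the diene, which gives the cis ring fusion, C20 cis to C17 and C11 trans to C17. The step needs this endo mode and one diene face; the endo mode is favoured by Lewis acid complexation and because it places only the small C20 methyl, not the C11 chain, under the diene. The face is fixed by the chair-like tether, in which the cis-1,3 pair C2–OTBS and C4–CH3 should both sit equatorial (ester axial, pointing away from the diene), since attack on the other face would force them syn-diaxial. C10 is formed as a temporary centre that is erased in step 18.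

Step 17
Reactants: 27 cis-fused 2α,15-bis(tert-butyldimethylsilyloxy)-1-oxo-6-ene adduct
Product: 28 cis-fused 2α,15-bis(tert-butyldimethylsilyloxy)-1-oxo saturated bicycle
Conditions: H2 (1 atm), PtO2, EtOAc, rt
Reagents that add atoms: none
Why: Heterogeneous hydrogenation saturates the only C=C bond (C6=C7) without creating a stereocentre; PtO2 is chosen to limit double-bond migration towards the ketone.

Step 18
Reactants: 28 cis-fused 2α,15-bis(tert-butyldimethylsilyloxy)-1-oxo saturated bicycle
Product: 30 C1(OTf)=C10 enol triflate, via potassium enolate 29 (not isolated)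
Conditions: KN(SiMe3)2, THF, −78 °C; Comins' reagent, −78 → −40 °C
Reagents that add atoms: N-(5-chloropyridin-2-yl)-N-(trifluoromethylsulfonyl)trifluoromethanesulfonamide, FC(F)(F)S(=O)(=O)N(c1ccc(Cl)cn1)S(=O)(=O)C(F)(F)F
Why: Kinetic deprotonation by the hindered amide base is expected at C10 rather than C2, because α-silyloxy ketones enolise away from the oxygen-bearing carbon and H10 is axial to the carbonyl; O-triflation then fixes the C1=C10 enol and removes the temporary C10 centre.

Step 19
Reactants: 30 C1(OTf)=C10 enol triflate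
Product: 31 2α,15-bis(tert-butyldimethylsilyloxy)-1(10)-ene
Conditions: Pd(OAc)2 (cat.), PPh3, HCO2H, Et3N, DMF, 60 °C
Reagents that add atoms: none
Why: Palladium-catalysed formate reduction of the enol triflate (oxidative addition, formate-to-hydride exchange, reductive elimination) puts hydrogen on C1 and leaves the C1=C10 alkene; the allylic silyl ether is not ionised.

Step 20
Reactants: 31 2α,15-bis(tert-butyldimethylsilyloxy)-1(10)-ene
Product: 32 2α,15-diol
Conditions: HF·pyridine, pyridine/THF, 0 °C → rt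
Reagents that add atoms: none
Why: Fluoride-mediated cleavage removes both silyl ethers; the 2α-hydroxyl is trans to the C4 ester on ring A and so cannot lactonise.

Step 21
Reactants: 32 2α,15-diol
Product: 33 methyl (1S,3R,5S,6R,8aS)-3-acetoxy-5-[(3R)-5-acetoxy-3-methylpentyl]-1,5,6-trimethyl-1,2,3,5,6,7,8,8a-octahydronaphthalene-1-carboxylate (CNP0209333.1)
Conditions: PPh3, DIAD, AcOH (excess of each), THF, 0 °C → rt
Reagents that add atoms: acetic acid, CC(=O)O
Why: Mitsunobu esterification acetylates the primary C15 hydroxyl and displaces the allylic C2 oxyphosphonium by acetate with inversion to the 2β (2R) acetate; SN2′ attack should be disfavoured because C10 is fully substituted and flanked by quaternary C9.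

**Compound list**

1 | (S)-5-(hydroxymethyl)dihydrofuran-2(3H)-one | O=C1O[C@H](CO)CC1 | starting material
2 | (S)-5-(trityloxymethyl)dihydrofuran-2(3H)-one | O=C1O[C@H](COC(c2ccccc2)(c2ccccc2)c2ccccc2)CC1 | intermediate
3 | lithium enolate of 2 | [Li]OC1=CC[C@@H](COC(c2ccccc2)(c2ccccc2)c2ccccc2)O1 | intermediate (not isolated)
4 | (3R,5S)-3-methyl-5-(trityloxymethyl)dihydrofuran-2(3H)-one (trans; minor cis epimer converges) | O=C1O[C@H](COC(c2ccccc2)(c2ccccc2)c2ccccc2)C[C@H]1C | intermediate
5 | lithium enolate of 4 | [Li]OC1=C(C)C[C@@H](COC(c2ccccc2)(c2ccccc2)c2ccccc2)O1 | intermediate (not isolated)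
6 | (3S,5S)-3-(hydroxymethyl)-3-methyl-5-(trityloxymethyl)dihydrofuran-2(3H)-one | O=C1O[C@H](COC(c2ccccc2)(c2ccccc2)c2ccccc2)C[C@@]1(C)CO | intermediate
7 | (3S,5S)-3-methyl-2-oxo-5-(trityloxymethyl)tetrahydrofuran-3-carbaldehyde | O=C1O[C@H](COC(c2ccccc2)(c2ccccc2)c2ccccc2)C[C@@]1(C)C=O | intermediate
8 | diethyl (E)-but-2-enylphosphonate | CCOP(=O)(C/C=C/C)OCC | starting material
9 | lithiated diethyl (E)-but-2-enylphosphonate | [Li]C(/C=C/C)P(=O)(OCC)OCC | intermediate (not isolated)
10 | (3S,5S)-3-methyl-3-[(1E,3E)-penta-1,3-dienyl]-5-(trityloxymethyl)dihydrofuran-2(3H)-one | O=C1O[C@H](COC(c2ccccc2)(c2ccccc2)c2ccccc2)C[C@@]1(C)/C=C/C=C/C | intermediate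
11 | potassium (2S,3E,5E)-2-[(2S)-2-hydroxy-3-(trityloxy)propyl]-2-methylhepta-3,5-dienoate | [K+].[O-]C(=O)[C@@](C)(C[C@H](O)COC(c1ccccc1)(c1ccccc1)c1ccccc1)/C=C/C=C/C | intermediate (not isolated)
12 | tert-butyldimethylsilyl (2S,3E,5E)-2-[(2S)-2-(tert-butyldimethylsilyloxy)-3-(trityloxy)propyl]-2-methylhepta-3,5-dienoate | CC(C)(C)[Si](C)(C)OC(=O)[C@@](C)(C[C@H](O[Si](C)(C)C(C)(C)C)COC(c1ccccc1)(c1ccccc1)c1ccccc1)/C=C/C=C/C | intermediate (not isolated)
13 | (2S,3E,5E)-2-[(2S)-2-(tert-butyldimethylsilyloxy)-3-(trityloxy)propyl]-2-methylhepta-3,5-dienoic acid | OC(=O)[C@@](C)(C[C@H](O[Si](C)(C)C(C)(C)C)COC(c1ccccc1)(c1ccccc1)c1ccccc1)/C=C/C=C/C | intermediate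
14 | methyl (2S,3E,5E)-2-[(2S)-2-(tert-butyldimethylsilyloxy)-3-(trityloxy)propyl]-2-methylhepta-3,5-dienoate | COC(=O)[C@@](C)(C[C@H](O[Si](C)(C)C(C)(C)C)COC(c1ccccc1)(c1ccccc1)c1ccccc1)/C=C/C=C/C | intermediate
15 | methyl (2S,3E,5E)-2-[(2S)-2-(tert-butyldimethylsilyloxy)-3-hydroxypropyl]-2-methylhepta-3,5-dienoate | COC(=O)[C@@](C)(C[C@H](O[Si](C)(C)C(C)(C)C)CO)/C=C/C=C/C | intermediate
16 | methyl (2S,3E,5E)-2-[(2S)-2-(tert-butyldimethylsilyloxy)-3-oxopropyl]-2-methylhepta-3,5-dienoate | COC(=O)[C@@](C)(C[C@H](O[Si](C)(C)C(C)(C)C)C=O)/C=C/C=C/C | intermediate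
17 | (R)-citronellol | CC(C)=CCC[C@@H](C)CCO | starting material
18 | tert-butyl{[(3R)-3,7-dimethyloct-6-enyl]oxy}dimethylsilane | CC(C)=CCC[C@@H](C)CCO[Si](C)(C)C(C)(C)C | intermediate
19 | ozonide (1,2,4-trioxolane) of 18 | CC1(C)OOC(CC[C@@H](C)CCO[Si](C)(C)C(C)(C)C)O1 | intermediate (not isolated)
20 | (4R)-6-(tert-butyldimethylsilyloxy)-4-methylhexanal | O=CCC[C@@H](C)CCO[Si](C)(C)C(C)(C)C | intermediate
21 | tert-butyldimethyl{[(3R)-3-methylhept-6-ynyl]oxy}silane | C#CCC[C@@H](C)CCO[Si](C)(C)C(C)(C)C | intermediate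
22 | (E)-alkenyl(dimethyl)alane from 21 | C[Al](C)/C=C(\C)CC[C@@H](C)CCO[Si](C)(C)C(C)(C)C | intermediate (not isolated)
23 | tert-butyl{[(3R,6E)-7-iodo-3,6-dimethylhept-6-enyl]oxy}dimethylsilane | I/C=C(\C)CC[C@@H](C)CCO[Si](C)(C)C(C)(C)C | intermediate
24 | (E)-alkenylchromium dichloride from 23 | Cl[Cr](Cl)/C=C(\C)CC[C@@H](C)CCO[Si](C)(C)C(C)(C)C | intermediate (not isolated)
25 | methyl (2S,3E,5E)-2-[(2S,4E,8R)-2,10-bis(tert-butyldimethylsilyloxy)-3-hydroxy-5,8-dimethyldec-4-enyl]-2-methylhepta-3,5-dienoate (carbinol epimers) | COC(=O)[C@@](C)(C[C@H](O[Si](C)(C)C(C)(C)C)C(O)/C=C(\C)CC[C@@H](C)CCO[Si](C)(C)C(C)(C)C)/C=C/C=C/C | intermediate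
26 | methyl (2S,3E,5E)-2-[(2S,4E,8R)-2,10-bis(tert-butyldimethylsilyloxy)-5,8-dimethyl-3-oxodec-4-enyl]-2-methylhepta-3,5-dienoate (trienone, key-step precursor) | COC(=O)[C@@](C)(C[C@H](O[Si](C)(C)C(C)(C)C)C(=O)/C=C(\C)CC[C@@H](C)CCO[Si](C)(C)C(C)(C)C)/C=C/C=C/C | intermediate
27 | cis-fused 2α,15-bis(tert-butyldimethylsilyloxy)-1-oxo-6-ene adduct (key-step product) | COC(=O)[C@@]1(C)C[C@H](O[Si](C)(C)C(C)(C)C)C(=O)[C@H]2[C@@H]1C=C[C@@H](C)[C@]2(C)CC[C@@H](C)CCO[Si](C)(C)C(C)(C)C | intermediate
28 | cis-fused 2α,15-bis(tert-butyldimethylsilyloxy)-1-oxo saturated bicycle | COC(=O)[C@@]1(C)C[C@H](O[Si](C)(C)C(C)(C)C)C(=O)[C@H]2[C@@H]1CC[C@@H](C)[C@]2(C)CC[C@@H](C)CCO[Si](C)(C)C(C)(C)C | intermediate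
29 | potassium C1=C10 enolate of 28 | COC(=O)[C@@]1(C)C[C@H](O[Si](C)(C)C(C)(C)C)C(O[K])=C2[C@@H]1CC[C@@H](C)[C@]2(C)CC[C@@H](C)CCO[Si](C)(C)C(C)(C)C | intermediate (not isolated)
30 | C1(OTf)=C10 enol triflate | COC(=O)[C@@]1(C)C[C@H](O[Si](C)(C)C(C)(C)C)C(OS(=O)(=O)C(F)(F)F)=C2[C@@H]1CC[C@@H](C)[C@]2(C)CC[C@@H](C)CCO[Si](C)(C)C(C)(C)C | intermediate
31 | 2α,15-bis(tert-butyldimethylsilyloxy)-1(10)-ene | COC(=O)[C@@]1(C)C[C@H](O[Si](C)(C)C(C)(C)C)C=C2[C@@H]1CC[C@@H](C)[C@]2(C)CC[C@@H](C)CCO[Si](C)(C)C(C)(C)C | intermediate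
32 | 2α,15-diol | COC(=O)[C@@]1(C)C[C@H](O)C=C2[C@@H]1CC[C@@H](C)[C@]2(C)CC[C@@H](C)CCO | intermediate
33 | methyl (1S,3R,5S,6R,8aS)-3-acetoxy-5-[(3R)-5-acetoxy-3-methylpentyl]-1,5,6-trimethyl-1,2,3,5,6,7,8,8a-octahydronaphthalene-1-carboxylate | COC(=O)[C@@]1(C)C[C@@H](OC(C)=O)C=C2[C@@H]1CC[C@@H](C)[C@]2(C)CC[C@@H](C)CCOC(C)=O | target

**Step count**

Total: 21 steps. Longest linear sequence: 17 steps (steps 1–9 and 14–21); the vinyl iodide branch is steps 10–13.

**Steps most likely to fail**

Step 16. The cycloaddition may be slow at the hindered β,β-disubstituted enone, so that Lewis-acid-induced diene decomposition or enone isomerisation competes, or the endo/facial preference may be eroded. The fallback changes the dienophile into a cationic one. It sets out from 26: ketalisation with 1,2-bis(trimethylsilyloxy)ethane and TMSOTf (cat.) in CH2Cl2 at −78 °C should give the trienone dioxolane F1. With more TMSOTf the dioxolane ionises to a ring-opened 2-alkoxyallyl cation, a far stronger dienophile, which should undergo the known cationic intramolecular [4+2] at low temperature under the same tether control and re-close to the adduct dioxolane F2. Mild hydrolysis (pyridinium tosylate, wet acetone) then returns to the route at 27.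

Step 18. Deprotonation may occur at the more acidic C2–H instead of the hindered C10–H, which would lead to the regioisomeric enol triflate.

Step 21. Inversion at the allylic C2 may be incomplete because of elimination to a diene, SN2′ attack, or participation of the C4 ester carbonyl at the activated carbon. The fallback avoids activating C2 and sets out from 32. MnO2 in CH2Cl2 should oxidise only the allylic alcohol to the 15-hydroxy-1(10)-en-2-one F3. Reduction with (S)-Me-CBS oxazaborolidine and BH3·SMe2, with the alkenyl arm as the large group, should give the 2β,15-diol F4. Immediate acetylation (Ac2O, pyridine, DMAP), before the cis hydroxy ester can lactonise, comes back to the route at 33.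

**Further compounds**

F1 | step 16 | ethylene ketal (1,3-dioxolane) of trienone 26 | COC(=O)[C@@](C)(C[C@H](O[Si](C)(C)C(C)(C)C)C1(OCCO1)/C=C(\C)CC[C@@H](C)CCO[Si](C)(C)C(C)(C)C)/C=C/C=C/C
F2 | step 16 | ethylene ketal (1,3-dioxolane) of adduct 27 | COC(=O)[C@@]1(C)C[C@H](O[Si](C)(C)C(C)(C)C)C3(OCCO3)[C@H]2[C@@H]1C=C[C@@H](C)[C@]2(C)CC[C@@H](C)CCO[Si](C)(C)C(C)(C)C
F3 | step 21 | 15-hydroxy-1(10)-en-2-one | COC(=O)[C@@]1(C)CC(=O)C=C2[C@@H]1CC[C@@H](C)[C@]2(C)CC[C@@H](C)CCO
F4 | step 21 | 2β,15-diol (2R) | COC(=O)[C@@]1(C)C[C@@H](O)C=C2[C@@H]1CC[C@@H](C)[C@]2(C)CC[C@@H](C)CCO
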